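**Plan**

1. Retrosynthesis: cut C7=C8 (olefination of a C8 phosphonate with a C1–C7 enal), then C10–Br (back to the 10,11-epoxide of the enone), then the bond between the ring carbinol carbon C12 and the octadienyl CH2 C13, then the chain bonds C13–C14 and C15–C16 (boron homologation, diyne coupling).
2. Enabling feature: ring atoms C9–C10=C11–C12 with oxygen on C9 and C12 are a cis-cyclopent-2-ene-1,4-diol in disguise. C12 is both oxygen-bearing and allylic to C10=C11, so the C12–H of its carbamate can be lithiated; C13 is an allylic CH2 that can migrate from boron as an sp3 carbon.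
3. Forward: a (2Z,5Z)-octadienyl pinacol boronate (4 steps) and the mono-carbamate of the desymmetrised diol (2 steps) are joined by lithiation, borylation, 1,2-metallate shift and C–B oxidation. The helpers leave again: the carbamate is expelled, boron is oxidised to the 12-OH, and the C9 carbinol (a lithium alkoxide during the coupling) is oxidised to the ketone.
4. Then bromine at C10 through epoxide and HBr, 12-O-silylation, a phosphonate at C8, Z-selective olefination with the enal, and global desilylation. No ring is formed in the route; the cyclopentene is bought.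
5. Stereochemistry: C12 from the enzymatically desymmetrised monoacetate (H replaced by C13 with retention); C4 from (S)-2-hydroxyglutarate; 14Z and 17Z from Lindlar hydrogenation, carried through boron chemistry without an allyl metal; 5E from a stabilised Wittig reaction; 7Z from an aryl phosphonate (Ando-type) olefination.

Key step: step 7

Remark: atoms are numbered as in prostanoids (C1 = ester carbon, C8–C12 = ring, C13–C20 = octadienyl chain); all starting materials are taken to be purchasable.

**Route**

Step 1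
Reactants: 1 1-bromopent-2-yne; 2 ethynylmagnesium bromide
Product: 3 hepta-1,4-diyne
Conditions: CuCl (5 mol %), THF, 0 °C to rt
Reagents that add atoms: none
Why: Copper-catalysed SN2 coupling of a propargylic bromide with an alkynyl Grignard reagent (skipped-diyne synthesis), in which CuCl directs attack to the CH2 carbon and holds back allene formation.

Step 2
Reactants: 3 hepta-1,4-diyne
Product: 5 2-(hepta-1,4-diyn-1-yl)-4,4,5,5-tetramethyl-1,3,2-dioxaborolane, via lithium hepta-1,4-diyn-1-ide 4 (not isolated)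
Conditions: n-BuLi, THF, −78 °C; iPrOBpin, −78 °C; HCl in Et2O, −78 °C to rt
Reagents that add atoms: 2-isopropoxy-4,4,5,5-tetramethyl-1,3,2-dioxaborolane, CC(C)OB1OC(C)(C)C(C)(C)O1
Why: Borylation of an acetylide: the terminal C–H is far more acidic than the skipped CH2, and acid releases isopropanol from the borate to give the alkynyl boronate.

Step 3
Reactants: 5 2-(hepta-1,4-diyn-1-yl)-4,4,5,5-tetramethyl-1,3,2-dioxaborolane
Product: 6 2-[(1Z,4Z)-hepta-1,4-dien-1-yl]-4,4,5,5-tetramethyl-1,3,2-dioxaborolane
Conditions: H2 (1 atm), Pd/CaCO3 poisoned with Pb(OAc)2 (Lindlar catalyst), quinoline, hexane, rt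
Reagents that add atoms: none
Why: Lindlar semihydrogenation adds H2 syn to each triple bond, so both olefins, including the alkenyl boronate, should form Z, with quinoline holding back over-reduction.

Step 4
Reactants: 6 2-[(1Z,4Z)-hepta-1,4-dien-1-yl]-4,4,5,5-tetramethyl-1,3,2-dioxaborolane
Product: 8 2-[(2Z,5Z)-octa-2,5-dien-1-yl]-4,4,5,5-tetramethyl-1,3,2-dioxaborolane, via chloromethyl boronate complex 7 (not isolated)
Conditions: ICH2Cl, n-BuLi, THF, −78 °C to rt
Reagents that add atoms: chloroiodomethane, ClCI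
Why: Matteson homologation: chloromethyllithium adds to boron and the alkenyl group migrates with loss of chloride and retention of its Z geometry, giving the allylic boronic ester without an allyl metal intermediate.

Step 5
Reactants: 9 (1S,4R)-cis-4-acetoxycyclopent-2-en-1-ol
Product: 10 (1S,4R)-4-acetoxycyclopent-2-en-1-yl N,N-diisopropylcarbamate
Conditions: iPr2NCOCl, Et3N, DMAP (cat.), CH2Cl2, reflux
Reagents that add atoms: N,N-diisopropylcarbamoyl chloride, CC(C)N(C(C)C)C(Cl)=O
Why: O-Carbamoylation of the free secondary alcohol under amine conditions, where no alkoxide forms and so no acetyl migration can erode the enantiopurity set by the enzymatic desymmetrisation of the meso diacetate.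

Step 6
Reactants: 10 (1S,4R)-4-acetoxycyclopent-2-en-1-yl N,N-diisopropylcarbamate
Product: 11 (1S,4R)-4-hydroxycyclopent-2-en-1-yl N,N-diisopropylcarbamate
Conditions: K2CO3 (cat.), MeOH, 0 °C to rt
Reagents that add atoms: none
Why: Base-catalysed methanolysis (transesterification) removes the acetate while the hindered N,N-diisopropylcarbamate is inert, and neither stereocentre is touched.

Step 7
Reactants: 11 (1S,4R)-4-hydroxycyclopent-2-en-1-yl N,N-diisopropylcarbamate; 8 2-[(2Z,5Z)-octa-2,5-dien-1-yl]-4,4,5,5-tetramethyl-1,3,2-dioxaborolane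
Product: 15 (1S,4R)-1-[(2Z,5Z)-octa-2,5-dien-1-yl]cyclopent-2-ene-1,4-diol, via dilithio carbamate 12 (not isolated), via lithium boronate complex 13 (not isolated), via tertiary allylic boronic ester 14 (not isolated)
Conditions: s-BuLi (2.3 equiv), TMEDA, Et2O, −78 °C; 8 (1.3 equiv), −78 °C to rt; then NaOH, H2O2, THF/H2O, 0 °C
Reagents that add atoms: hydrogen peroxide, OO
Why: The first equivalent of s-BuLi turns the C9 hydroxyl into a lithium alkoxide, which cannot leave and so blocks 1,4-elimination to a cyclopentadiene, and the second removes the C12–H, acidified by the carbamate oxygen and by the C10=C11 double bond, with retention to give the carbamate-chelated, configurationally stable organolithium 12. Boronic ester 8 is captured at C12 on the lithium-bearing face (complex 13), and on warming the octadienyl group shifts from boron to C12 anti to the departing carbamate (1,2-metallate rearrangement) to give 14, whose C–B bond is then oxidised with retention to the tertiary alcohol. The closest known reaction type is the lithiation–borylation of secondary allylic carbamates to tertiary allylic boronic esters and alcohols, a Matteson-type 1,2-metallate rearrangement. No ring is closed. The new stereocentre C12 is controlled solely by the configuration of the carbamate carbon of 11 (from the enzymatically desymmetrised 9): C13 takes the place of the hydrogen with retention and the oxygen returns to its original face, which is the 12R arrangement of the target. The step needs α- rather than γ-borylation (C12, not C10), secured by chelation of lithium to the carbamate at C12 and by the bulk of the pinacol boronate next to the C9 alkoxide, and it needs both Z olefins to survive, secured because the migrating terminus is the sp3 carbon C13 and no allyl metal or allylic transposition is involved.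

Step 8
Reactants: 15 (1S,4R)-1-[(2Z,5Z)-octa-2,5-dien-1-yl]cyclopent-2-ene-1,4-diol
Product: 16 (4S)-4-hydroxy-4-[(2Z,5Z)-octa-2,5-dien-1-yl]cyclopent-2-en-1-one
Conditions: MnO2 (excess), CH2Cl2, rt
Reagents that add atoms: none
Why: Chemoselective MnO2 oxidation of the secondary allylic alcohol (the tertiary alcohol and the skipped diene are inert), which erases the C9 stereocentre once it has served as the desymmetrisation handle.

Step 9
Reactants: 16 (4S)-4-hydroxy-4-[(2Z,5Z)-octa-2,5-dien-1-yl]cyclopent-2-en-1-one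
Product: 17 (1S,4S,5R)-4-hydroxy-4-[(2Z,5Z)-octa-2,5-dien-1-yl]-6-oxabicyclo[3.1.0]hexan-2-one (oxirane cis to the hydroxyl)
Conditions: 30% aq H2O2, NaOH (0.2 equiv), MeOH, 0 °C
Reagents that add atoms: hydrogen peroxide, OO
Why: Weitz–Scheffer nucleophilic epoxidation attacks only the electron-poor C10=C11 bond, with hydroperoxide expected on the hydroxyl face (anti to the octadienyl chain), where Payne rearrangement is geometrically impossible; the two oxirane centres are lost in the next step.

Step 10
Reactants: 17 (1S,4S,5R)-4-hydroxy-4-[(2Z,5Z)-octa-2,5-dien-1-yl]-6-oxabicyclo[3.1.0]hexan-2-one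
Product: 19 (4S)-2-bromo-4-hydroxy-4-[(2Z,5Z)-octa-2,5-dien-1-yl]cyclopent-2-en-1-one, via trans-bromohydrin 18 (not isolated)
Conditions: 48% aq HBr (1.5 equiv), acetone, 0 °C to rt
Reagents that add atoms: hydrogen bromide, Br
Why: Acid-promoted opening of the α,β-epoxy ketone by bromide at C10 (activated by the carbonyl and remote from the quaternary C12) followed by loss of the β-hydroxyl through the enol should give the 2-bromoenone, while the isolated Z olefins do not react with cold aqueous HBr.

Step 11
Reactants: 19 (4S)-2-bromo-4-hydroxy-4-[(2Z,5Z)-octa-2,5-dien-1-yl]cyclopent-2-en-1-one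
Product: 20 (4S)-2-bromo-4-[(2Z,5Z)-octa-2,5-dien-1-yl]-4-(triethylsilyloxy)cyclopent-2-en-1-one
Conditions: Et3SiOTf, 2,6-lutidine, CH2Cl2, −78 to 0 °C
Reagents that add atoms: triethylsilyl trifluoromethanesulfonate, CC[Si](CC)(CC)OS(=O)(=O)C(F)(F)F
Why: Silylation of the hindered tertiary alcohol with a silyl triflate and a non-nucleophilic base, so that the C8 enolate can be formed in the next step.

Step 12
Reactants: 20 (4S)-2-bromo-4-[(2Z,5Z)-octa-2,5-dien-1-yl]-4-(triethylsilyloxy)cyclopent-2-en-1-one
Product: 23 diphenyl {(2R)-4-bromo-2-[(2Z,5Z)-octa-2,5-dien-1-yl]-5-oxo-2-(triethylsilyloxy)cyclopent-3-en-1-yl}phosphonate (C1 epimers), via lithium enolate 21 (not isolated), via diphenyl phosphonite 22 (not isolated)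
Conditions: LiN(iPr)2 (1.1 equiv), THF, −78 °C; added to ClP(OPh)2, THF, −78 °C; t-BuOOH (decane), −78 to 0 °C
Reagents that add atoms: diphenyl phosphorochloridite, ClP(Oc1ccccc1)Oc1ccccc1; tert-butyl hydroperoxide, CC(C)(C)OO
Why: Kinetic deprotonation at C8 (the only enolisable position), C-phosphitylation of the enolate by the soft trivalent phosphorus chloride and oxidation to the phosphonate (enolate phosphitylation–oxidation route to β-keto phosphonates); the C8 centre becomes sp2 in step 16, so its epimers converge.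

Step 13
Reactants: 24 dimethyl (2S)-2-hydroxypentanedioate
Product: 25 dimethyl (2S)-2-(tert-butyldimethylsilyloxy)pentanedioate
Conditions: TBSCl, imidazole, DMF, rt
Reagents that add atoms: tert-butyldimethylsilyl chloride, CC(C)(C)[Si](C)(C)Cl
Why: Standard silylation of the secondary alcohol, which also prevents lactonisation onto the distal ester; the chiral-pool stereocentre (future C4) is untouched.

Step 14
Reactants: 25 dimethyl (2S)-2-(tert-butyldimethylsilyloxy)pentanedioate
Product: 26 methyl (4S)-4-(tert-butyldimethylsilyloxy)-5-oxopentanoate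
Conditions: iBu2AlH (1.05 equiv), CH2Cl2, −78 °C; MeOH, aq potassium sodium tartrate
Reagents that add atoms: none
Why: Regioselective half-reduction: the ester next to the silyloxy group is the more electrophilic and its aluminium hemiacetal is stabilised by the α-oxygen, so one hydride should go there and the aldehyde is released only on work-up.

Step 15
Reactants: 26 methyl (4S)-4-(tert-butyldimethylsilyloxy)-5-oxopentanoate; 27 (formylmethylene)triphenylphosphorane
Product: 28 methyl (4S,5E)-4-(tert-butyldimethylsilyloxy)-7-oxohept-5-enoate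
Conditions: toluene, 80 °C
Reagents that add atoms: none
Why: Wittig reaction of a stabilised ylide gives the E enal, and a second homologation is disfavoured because the product enal is less electrophilic than the α-silyloxy aldehyde.

Step 16
Reactants: 23 diphenyl {(2R)-4-bromo-2-[(2Z,5Z)-octa-2,5-dien-1-yl]-5-oxo-2-(triethylsilyloxy)cyclopent-3-en-1-yl}phosphonate; 28 methyl (4S,5E)-4-(tert-butyldimethylsilyloxy)-7-oxohept-5-enoate
Product: 30 methyl (4S,5E,7Z,12R,14Z,17Z)-10-bromo-4-(tert-butyldimethylsilyloxy)-9-oxo-12-(triethylsilyloxy)prosta-5,7,10,14,17-pentaenoate, via sodium salt 29 (not isolated)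
Conditions: NaH, THF, 0 °C; 28, −78 to −20 °C
Reagents that add atoms: none
Why: Horner–Wadsworth–Emmons olefination in its Ando variant: the electron-poor aryloxy groups make addition irreversible and elimination fast, so the kinetic adduct should place the aldehyde residue C6 cis to the ring carbonyl C9 (7Z), a preference reinforced by the quaternary silyloxy-bearing C12 on the other side.

Step 17
Reactants: 30 methyl (4S,5E,7Z,12R,14Z,17Z)-10-bromo-4-(tert-butyldimethylsilyloxy)-9-oxo-12-(triethylsilyloxy)prosta-5,7,10,14,17-pentaenoate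
Product: 31 methyl (4S,5E,7Z,12R,14Z,17Z)-10-bromo-4,12-dihydroxy-9-oxoprosta-5,7,10,14,17-pentaenoate
Conditions: HF·pyridine, pyridine, THF, 0 °C to rt
Reagents that add atoms: none
Why: Fluoride-mediated cleavage of both silyl ethers under buffered, non-basic conditions that should spare the cross-conjugated bromodienone and avoid lactonisation of the γ-hydroxy ester.

**Compound list**

1 | 1-bromopent-2-yne | CCC#CCBr | starting material
2 | ethynylmagnesium bromide | C#C[Mg]Br | starting material
3 | hepta-1,4-diyne | CCC#CCC#C | intermediate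
4 | lithium hepta-1,4-diyn-1-ide | CCC#CCC#C[Li] | intermediate
5 | 2-(hepta-1,4-diyn-1-yl)-4,4,5,5-tetramethyl-1,3,2-dioxaborolane | CCC#CCC#CB1OC(C)(C)C(C)(C)O1 | intermediate
6 | 2-[(1Z,4Z)-hepta-1,4-dien-1-yl]-4,4,5,5-tetramethyl-1,3,2-dioxaborolane | CC/C=C\C/C=C\B1OC(C)(C)C(C)(C)O1 | intermediate
7 | lithium (chloromethyl)[(1Z,4Z)-hepta-1,4-dien-1-yl](pinacolato)borate (chloromethyl boronate complex) | CC/C=C\C/C=C\[B-]1(CCl)OC(C)(C)C(C)(C)O1.[Li+] | intermediate
8 | 2-[(2Z,5Z)-octa-2,5-dien-1-yl]-4,4,5,5-tetramethyl-1,3,2-dioxaborolane | CC/C=C\C/C=C\CB1OC(C)(C)C(C)(C)O1 | intermediate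
9 | (1S,4R)-cis-4-acetoxycyclopent-2-en-1-ol | O[C@@H]1C=C[C@H](OC(C)=O)C1 | starting material
10 | (1S,4R)-4-acetoxycyclopent-2-en-1-yl N,N-diisopropylcarbamate | CC(C)N(C(C)C)C(=O)O[C@@H]1C=C[C@H](OC(C)=O)C1 | intermediate
11 | (1S,4R)-4-hydroxycyclopent-2-en-1-yl N,N-diisopropylcarbamate | CC(C)N(C(C)C)C(=O)O[C@@H]1C=C[C@H](O)C1 | intermediate
12 | dilithio carbamate: 1-lithio-4-(lithiooxy)cyclopent-2-en-1-yl N,N-diisopropylcarbamate, lithium on the face of the former C1–H, C4 as in 11 | CC(C)N(C(C)C)C(=O)O[C@]1([Li])C=C[C@H](O[Li])C1 | intermediate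
13 | lithium boronate complex of 12 and 8, boron on the face of the former C–Li bond | CC(C)N(C(C)C)C(=O)O[C@]1([B-]2(C/C=C\C/C=C\CC)OC(C)(C)C(C)(C)O2)C=C[C@H](O[Li])C1.[Li+] | intermediate
14 | tertiary allylic boronic ester: 2-{4-(lithiooxy)-1-[(2Z,5Z)-octa-2,5-dien-1-yl]cyclopent-2-en-1-yl}-4,4,5,5-tetramethyl-1,3,2-dioxaborolane, boron cis to the C4 oxygen | CC/C=C\C/C=C\C[C@@]1(B2OC(C)(C)C(C)(C)O2)C=C[C@H](O[Li])C1 | intermediate
15 | (1S,4R)-1-[(2Z,5Z)-octa-2,5-dien-1-yl]cyclopent-2-ene-1,4-diol | CC/C=C\C/C=C\C[C@@]1(O)C=C[C@H](O)C1 | intermediate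
16 | (4S)-4-hydroxy-4-[(2Z,5Z)-octa-2,5-dien-1-yl]cyclopent-2-en-1-one | CC/C=C\C/C=C\C[C@@]1(O)C=CC(=O)C1 | intermediate
17 | (1S,4S,5R)-4-hydroxy-4-[(2Z,5Z)-octa-2,5-dien-1-yl]-6-oxabicyclo[3.1.0]hexan-2-one | CC/C=C\C/C=C\C[C@@]1(O)[C@@H]2O[C@@H]2C(=O)C1 | intermediate
18 | trans-bromohydrin: (2R,3S,4S)-2-bromo-3,4-dihydroxy-4-[(2Z,5Z)-octa-2,5-dien-1-yl]cyclopentan-1-one | CC/C=C\C/C=C\C[C@@]1(O)[C@H](O)[C@@H](Br)C(=O)C1 | intermediate
19 | (4S)-2-bromo-4-hydroxy-4-[(2Z,5Z)-octa-2,5-dien-1-yl]cyclopent-2-en-1-one | CC/C=C\C/C=C\C[C@@]1(O)C=C(Br)C(=O)C1 | intermediate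
20 | (4S)-2-bromo-4-[(2Z,5Z)-octa-2,5-dien-1-yl]-4-(triethylsilyloxy)cyclopent-2-en-1-one | CC/C=C\C/C=C\C[C@@]1(O[Si](CC)(CC)CC)C=C(Br)C(=O)C1 | intermediate
21 | lithium enolate of 20 (C5=C1–OLi) | CC/C=C\C/C=C\C[C@@]1(O[Si](CC)(CC)CC)C=C(Br)C(O[Li])=C1 | intermediate
22 | diphenyl phosphonite: diphenyl {(2R)-4-bromo-2-[(2Z,5Z)-octa-2,5-dien-1-yl]-5-oxo-2-(triethylsilyloxy)cyclopent-3-en-1-yl}phosphonite (C1 epimers) | CC/C=C\C/C=C\C[C@@]1(O[Si](CC)(CC)CC)C=C(Br)C(=O)C1P(Oc1ccccc1)Oc1ccccc1 | intermediate
23 | diphenyl {(2R)-4-bromo-2-[(2Z,5Z)-octa-2,5-dien-1-yl]-5-oxo-2-(triethylsilyloxy)cyclopent-3-en-1-yl}phosphonate (C1 epimers) | CC/C=C\C/C=C\C[C@@]1(O[Si](CC)(CC)CC)C=C(Br)C(=O)C1P(=O)(Oc1ccccc1)Oc1ccccc1 | intermediate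
24 | dimethyl (2S)-2-hydroxypentanedioate | COC(=O)CC[C@H](O)C(=O)OC | starting material
25 | dimethyl (2S)-2-(tert-butyldimethylsilyloxy)pentanedioate | COC(=O)CC[C@H](O[Si](C)(C)C(C)(C)C)C(=O)OC | intermediate
26 | methyl (4S)-4-(tert-butyldimethylsilyloxy)-5-oxopentanoate | COC(=O)CC[C@H](O[Si](C)(C)C(C)(C)C)C=O | intermediate
27 | (formylmethylene)triphenylphosphorane | O=CC=P(c1ccccc1)(c1ccccc1)c1ccccc1 | starting material
28 | methyl (4S,5E)-4-(tert-butyldimethylsilyloxy)-7-oxohept-5-enoate | COC(=O)CC[C@H](O[Si](C)(C)C(C)(C)C)/C=C/C=O | intermediate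
29 | sodium salt of 23 (sodium enolate of the β-keto phosphonate) | CC/C=C\C/C=C\C[C@@]1(O[Si](CC)(CC)CC)C=C(Br)C(O[Na])=C1P(=O)(Oc1ccccc1)Oc1ccccc1 | intermediate
30 | methyl (4S,5E,7Z,12R,14Z,17Z)-10-bromo-4-(tert-butyldimethylsilyloxy)-9-oxo-12-(triethylsilyloxy)prosta-5,7,10,14,17-pentaenoate | CC/C=C\C/C=C\C[C@@]1(O[Si](CC)(CC)CC)C=C(Br)C(=O)/C1=C\C=C\[C@@H](O[Si](C)(C)C(C)(C)C)CCC(=O)OC | intermediate
31 | methyl (4S,5E,7Z,12R,14Z,17Z)-10-bromo-4,12-dihydroxy-9-oxoprosta-5,7,10,14,17-pentaenoate | CC/C=C\C/C=C\C[C@@]1(O)C=C(Br)C(=O)/C1=C\C=C\[C@@H](O)CCC(=O)OC | target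

**Step count and risks**

Total step count: 17. Longest linear sequence: 12 steps (steps 1–4, 7–12, 16, 17).

The three steps most likely to fail:

Step 7. Lithiation of the dianion may be incomplete or may not hold its configuration, boron may be taken up at the γ-carbon C10, or the crowded boronate complex may not rearrange. The fallback reverses the polarity of the coupling and uses the C9 stereocentre for 1,3-induction; it sets out from 9 and 8 and returns to the route at 15. Oxidation of 9 (MnO2, CH2Cl2) should give (1R)-4-oxocyclopent-2-en-1-yl acetate F1, enzymatic deacetylation (wheat-germ lipase, pH 7 buffer) should give (4R)-4-hydroxycyclopent-2-en-1-one F2, and silylation (TBSCl, imidazole) should give (4R)-4-(tert-butyldimethylsilyloxy)cyclopent-2-en-1-one F3. Boronic ester 8 is oxidised (NaOH, H2O2) to (2Z,5Z)-octa-2,5-dien-1-ol F4 and converted (MsCl, 2,4,6-collidine, LiCl, DMF, 0 °C) into (2Z,5Z)-1-chloroocta-2,5-diene F5. Activated barium (from BaI2 and lithium biphenylide, THF, −78 °C) should turn F5 into [(2Z,5Z)-octa-2,5-dien-1-yl]barium chloride F6. This reagent is expected to keep its Z geometry at −78 °C and to add through its α-carbon in a 1,2 sense to F3, anti to the silyloxy group, giving (1S,4R)-4-(tert-butyldimethylsilyloxy)-1-[(2Z,5Z)-octa-2,5-dien-1-yl]cyclopent-2-en-1-ol F7. TBAF in THF then gives 15.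

Step 12. The enolate may be phosphitylated on oxygen instead of carbon, may exchange protons with the product, or may lose the β-silyloxy group. The fallback leaves phosphorus out and makes the C7=C8 bond by aldol condensation; it sets out from 20 (with 28) and returns at 30. The lithium enolate of 20 (LiN(iPr)2, THF, −78 °C) adds to 28 to give the aldol adduct methyl (4S,5E)-7-{4-bromo-2-[(2Z,5Z)-octa-2,5-dien-1-yl]-5-oxo-2-(triethylsilyloxy)cyclopent-3-en-1-yl}-4-(tert-butyldimethylsilyloxy)-7-hydroxyhept-5-enoate F8 (ring configured as in 20, diastereomers at C7 and C8). Mesylation and base-induced elimination (MsCl, Et3N, then DBU) are expected to favour the 7E dienone, methyl (4S,5E,7E,12R,14Z,17Z)-10-bromo-4-(tert-butyldimethylsilyloxy)-9-oxo-12-(triethylsilyloxy)prosta-5,7,10,14,17-pentaenoate F9. Irradiation (350 nm, benzene) should equilibrate the C7=C8 geometry; 30 is separated by chromatography and the 7E isomer is recycled.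

Step 16. Z selectivity may erode through equilibration of the adducts, or addition at the hindered C8 may be sluggish. The fallback corrects the geometry after the chain is complete instead of during olefination; it sets out from the crude geometric mixture containing 30 and returns at 31. The mixture is desilylated as in step 17, and the free diols are separated by chromatography into 31 and methyl (4S,5E,7E,12R,14Z,17Z)-10-bromo-4,12-dihydroxy-9-oxoprosta-5,7,10,14,17-pentaenoate F10. F10 is irradiated (350 nm, benzene) to re-equilibrate the C7=C8 geometry and is recycled through the same separation.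

Further compounds
F1 | step 7 | (1R)-4-oxocyclopent-2-en-1-yl acetate | CC(=O)O[C@H]1C=CC(=O)C1
F2 | step 7 | (4R)-4-hydroxycyclopent-2-en-1-one | O=C1C=C[C@H](O)C1
F3 | step 7 | (4R)-4-(tert-butyldimethylsilyloxy)cyclopent-2-en-1-one | O=C1C=C[C@H](O[Si](C)(C)C(C)(C)C)C1
F4 | step 7 | (2Z,5Z)-octa-2,5-dien-1-ol | CC/C=C\C/C=C\CO
F5 | step 7 | (2Z,5Z)-1-chloroocta-2,5-diene | CC/C=C\C/C=C\CCl
F6 | step 7 | [(2Z,5Z)-octa-2,5-dien-1-yl]barium chloride | CC/C=C\C/C=C\C[Ba]Cl
F7 | step 7 | (1S,4R)-4-(tert-butyldimethylsilyloxy)-1-[(2Z,5Z)-octa-2,5-dien-1-yl]cyclopent-2-en-1-ol | CC/C=C\C/C=C\C[C@@]1(O)C=C[C@H](O[Si](C)(C)C(C)(C)C)C1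
F8 | step 12 | methyl (4S,5E)-7-{4-bromo-2-[(2Z,5Z)-octa-2,5-dien-1-yl]-5-oxo-2-(triethylsilyloxy)cyclopent-3-en-1-yl}-4-(tert-butyldimethylsilyloxy)-7-hydroxyhept-5-enoate | CC/C=C\C/C=C\C[C@@]1(O[Si](CC)(CC)CC)C=C(Br)C(=O)C1C(O)/C=C/[C@@H](O[Si](C)(C)C(C)(C)C)CCC(=O)OC
F9 | step 12 | methyl (4S,5E,7E,12R,14Z,17Z)-10-bromo-4-(tert-butyldimethylsilyloxy)-9-oxo-12-(triethylsilyloxy)prosta-5,7,10,14,17-pentaenoate | CC/C=C\C/C=C\C[C@@]1(O[Si](CC)(CC)CC)C=C(Br)C(=O)/C1=C/C=C/[C@@H](O[Si](C)(C)C(C)(C)C)CCC(=O)OC
F10 | step 16 | methyl (4S,5E,7E,12R,14Z,17Z)-10-bromo-4,12-dihydroxy-9-oxoprosta-5,7,10,14,17-pentaenoate | CC/C=C\C/C=C\C[C@@]1(O)C=C(Br)C(=O)/C1=C/C=C/[C@@H](O)CCC(=O)OC
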